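## Retrosynthetic overview

1. The α-methylene ketone and the 12-OH come from a syn-12,15-diol and this from a tetracyclic 12-ketone. The bicyclo[3.2.1]octene (C8, C9, C11–C16) is opened at C13–C16 (Pd(PPh3)4-catalysed enolate alkenylation) and at C11–C15 (deconjugative alkylation with 2,3-dibromopropene) to an A/B/C enone.
2. Ring C comes from a Robinson-type annulation on the C9 ketone of an AB trans-decalin.
3. Ring A is closed by the C3–C4 bond: hydrogen-atom transfer to an isopropenyl group on C5 gives the tertiary C4 radical, which adds 6-endo to C3 of a vinyl ketone C1(=O)–C2=C3 carried by C10.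
4. The enabling feature: C4 is a quaternary carbon with two methyl groups next to the ring-fusion carbon C5, and the oxygenated C1 sits on the quaternary C10. Ring A is therefore "isopropenyl donor on C5 plus acryloyl acceptor on C10", and the carbonyl that activates C3 later becomes the 1α-acetate.
5. Ring B is bought as p-benzoquinone mono-ketal. Ring order: B (given), A (key step), C (annulation), bridged five-membered ring (alkylation, alkenylation).

Key step: step 5

Numbering: from the decalin stage on, target numbering is used. Ring A is C1–C5 and C10; ring B is C5–C10; the bicyclo[3.2.1]octene is C8, C9, C11–C16 with C12 as one-carbon bridge and C15–C16 as two-carbon bridge; C17 is the exocyclic CH2 and C20 the methyl on C10. α is the face of C20, β the face of H-5.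

Remark: (S)-BINAP is assumed to deliver the isopropenyl group to the enone face that gives the (S) adduct, by analogy with the usual facial sense for cyclohexenones; if the sense is opposite, (R)-BINAP is used.

Remark: the allylic oxidation in step 15 is assumed to deliver oxygen on the exo face of the two-carbon bridge (the face syn to C12), the less hindered face of that bridge.

## Route

Step 1
Reactants: 1 1,4-dioxaspiro[4.5]deca-6,9-dien-8-one (p-benzoquinone mono-ethylene ketal); 2 potassium trifluoro(prop-1-en-2-yl)borate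
Product: 3 (S)-10-(prop-1-en-2-yl)-1,4-dioxaspiro[4.5]dec-6-en-8-one
Conditions: [Rh(cod)2]BF4 (3 mol %), (S)-BINAP, Et3N, toluene/H2O, 25 °C; 1.0 equiv of 2
Reagents that add atoms: none
Why: Hayashi–Miyaura asymmetric conjugate addition of an alkenyl–rhodium species to one enone unit of the symmetrical dienone should set the C5 stereocentre under ligand control, and the adduct is less reactive than 1, which limits double addition.

Step 2
Reactants: 3
Product: 4 (9R,10S)-9-methyl-10-(prop-1-en-2-yl)-1,4-dioxaspiro[4.5]dec-6-en-8-one (methyl trans to isopropenyl; the C9 epimer is equally usable)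
Conditions: LiN(i-Pr)2, THF, −78 °C; MeI, −78 → −30 °C
Reagents that add atoms: iodomethane CI
Why: Kinetic α′-enolate alkylation, the CH2 between the carbonyl and the isopropenyl-bearing carbon being the only enolisable position; the new centre is re-enolised in step 3, so its configuration does not matter.

Step 3
Reactants: 4; 5 acrolein (prop-2-enal)
Product: 6 (9S,10R)-9-(1-hydroxyprop-2-en-1-yl)-9-methyl-10-(prop-1-en-2-yl)-1,4-dioxaspiro[4.5]dec-6-en-8-one (both carbinol epimers)
Conditions: LiN(i-Pr)2, THF, −78 °C; 5, −78 °C; AcOH quench at −78 °C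
Reagents that add atoms: none
Why: Lithium enolate aldol addition (1,2 to acrolein) should occur on the enolate face opposite the adjacent isopropenyl group, which sets the quaternary C10 with the new C1 carbon trans and the methyl cis to isopropenyl; the carbinol centre is removed in step 4.

Step 4
Reactants: 6
Product: 7 (9S,10R)-9-methyl-9-(prop-2-enoyl)-10-(prop-1-en-2-yl)-1,4-dioxaspiro[4.5]dec-6-en-8-one
Conditions: Dess–Martin periodinane, CH2Cl2, 0 → 25 °C
Reagents that add atoms: none
Why: Dess–Martin oxidation of the secondary allylic alcohol gives the non-enolisable 1,3-diketone with its vinyl ketone under neutral conditions that avoid retro-aldol and retro-Claisen cleavage.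

Step 5
Reactants: 7
Product: 10 decalin enedione ketal: 6,6-ethylenedioxy-4,4,10-trimethyl-trans-decal-7-ene-1,9-dione (5R,10S; 5β-H; 10α-CH3), via tertiary C4 radical 8 (not isolated), via C2 alpha-keto radical 9 (not isolated)
Conditions: Fe(acac)3 (30 mol %), PhSiH3, EtOH/ethylene glycol, 60 °C
Reagents that add atoms: none
Why: The Fe–H species formed from Fe(acac)3 and PhSiH3 in ethanol transfers a hydrogen atom to the terminal CH2 of the electron-rich isopropenyl group and gives the tertiary C4 radical 8, which adds to the unsubstituted terminus C3 of the vinyl ketone on C10; the α-keto radical 9 is then reduced by divalent iron and protonated by the solvent. The closest known reaction type is the iron-hydride reductive olefin coupling in its intramolecular form (MHAT-initiated Giese cyclization of isopropenyl-bearing cyclohexenones). Ring A closes in the 6-endo-trig mode, preferred over 5-exo attack at C2 by polarity matching and by the unhindered CH2 terminus. No new stereocentre is formed: the trans ring fusion follows from the trans, diequatorial isopropenyl and acryloyl groups set in steps 1 and 3, and the step creates the all-carbon quaternary C4. The selectivity needed is hydrogen-atom transfer to the 1,1-disubstituted alkene and not to the two electron-poor alkenes, which the electronic preference of the metal hydride secures; the ring B enone cannot trap the radical because attack at C7 would close a four-membered ring. In one operation the monocyclic 7 should become the AB trans-decalin with C1, C6 and C9 differentiated as saturated ketone, ketal and enone.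

Step 6
Reactants: 10
Product: 11 6,6-ethylenedioxy-1α-hydroxy-4,4,10-trimethyl-trans-decal-7-en-9-one
Conditions: NaBH4, MeOH/CH2Cl2, −78 → −40 °C
Reagents that add atoms: none
Why: Chemoselective borohydride reduction: the saturated C1 ketone is more electrophilic than the conjugated C9 carbonyl, and axial hydride delivery on the β face, anti to the axial C10 methyl, should give the equatorial 1α-alcohol.

Step 7
Reactants: 11
Product: 12 6,6-ethylenedioxy-1α-triethylsilyloxy-4,4,10-trimethyl-trans-decal-7-en-9-one
Conditions: Et3SiOTf, 2,6-lutidine, CH2Cl2, −78 → 0 °C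
Reagents that add atoms: triethylsilyl trifluoromethanesulfonate CC[Si](CC)(CC)OS(=O)(=O)C(F)(F)F
Why: Silylation masks the β-hydroxy ketone against retro-aldol cleavage in the basic annulation; ketone-derived dioxolanes tolerate silyl triflate with lutidine at low temperature.

Step 8
Reactants: 12
Product: 13 6,6-ethylenedioxy-1α-triethylsilyloxy-4,4,10-trimethyl-trans-decalin-9-one
Conditions: H2 (1 atm), Pd on carbon (Pd/C), EtOAc, 25 °C
Reagents that add atoms: none
Why: Heterogeneous hydrogenation of the disubstituted C7=C8 enone bond, the only C=C present; ketal and silyl ether are inert.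

Step 9
Reactants: 13; 14 3-(trimethylsilyl)but-3-en-2-one
Product: 17 tricyclic enone: ring C (C8, C9, C11–C14) fused at C8–C9; C9=C11 double bond; 12-oxo; 6,6-ethylenedioxy; 1α-OSiEt3; 5β-H; 10α-CH3; C8 epimers, via alpha-silyl diketone 15 (not isolated), via 1,5-diketone 16 (not isolated)
Conditions: LiN(i-Pr)2, THF, −78 °C; 14, −78 → −30 °C; then NaOMe, MeOH, 25 → 50 °C
Reagents that add atoms: none
Why: Robinson annulation with an α-silyl vinyl ketone: the only possible enolate of 13 (at C8, since C10 is quaternary) adds to 14, methoxide removes the silyl group, and the methyl ketone closes onto C9 by aldol condensation; the C8 centre is erased in step 13.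

Step 10
Reactants: 17
Product: 18 1α-hydroxy tricyclic 9(11)-ene-6,12-dione
Conditions: PPTS, acetone/H2O, 50 °C
Reagents that add atoms: water O
Why: Mild acid hydrolysis removes the dioxolane and the triethylsilyl ether in one operation; at this stage the C6 ketone is not β,γ to any alkene, so no conjugation can occur.

Step 11
Reactants: 18
Product: 19 1α,6α-dihydroxy tricyclic 9(11)-en-12-one
Conditions: NaBH4, MeOH/CH2Cl2, −78 → −40 °C
Reagents that add atoms: none
Why: Borohydride reduces the isolated C6 ketone faster than the conjugated C12 enone, and since the α face of C6 is blocked by the syn-axial C10 and C4 methyl groups, hydride should enter from the β face and give the axial 6α-alcohol.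

Step 12
Reactants: 19
Product: 20 1α,6α-diacetoxy tricyclic 9(11)-en-12-one
Conditions: Ac2O, DMAP (cat.), pyridine, 50 °C
Reagents that add atoms: acetic anhydride CC(=O)OC(C)=O
Why: DMAP-catalysed acetylation installs both acetates of the target; warming is needed for the hindered axial 6α-hydroxyl.

Step 13
Reactants: 20; 21 2,3-dibromoprop-1-ene
Product: 22 1α,6α-diacetoxy-11β-(2-bromoprop-2-en-1-yl) tricyclic 8(9)-en-12-one
Conditions: KOt-Bu, t-BuOH/THF, 0 °C; 21
Reagents that add atoms: none
Why: Deconjugative α-alkylation: the thermodynamic extended dienolate (γ-deprotonation at C8) is alkylated at C11 by the allylic bromide of 21, which leaves the tetrasubstituted C8=C9 alkene, and the electrophile should enter on the β face, anti to the axial C10 methyl, setting C11.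

Step 14
Reactants: 22
Product: 23 tetracyclic ketone: 1α,6α-diacetoxy-12-oxo-8(9),16(17)-diene with C15 as CH2 (bicyclo[3.2.1]octene closed)
Conditions: Pd(PPh3)4 (10 mol %), PhOK, THF, 70 °C
Reagents that add atoms: none
Why: Intramolecular ketone α-alkenylation: zerovalent palladium inserts into the vinyl bromide, the C13 enolate couples with it and reductive elimination closes the five-membered ring (5-exo) to the bicyclo[3.2.1]octene; C13 is fixed cis to C11 by the ring, and phenoxide cannot cleave alkyl acetates for thermodynamic reasons.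

Step 15
Reactants: 23
Product: 24 15-exo-hydroxy derivative of 23 (OH on C15 pointing toward the C12 bridge)
Conditions: SeO2 (0.5 equiv), t-BuOOH, CH2Cl2, 0 → 25 °C
Reagents that add atoms: selenium dioxide O=[Se]=O; tert-butyl hydroperoxide CC(C)(C)OO
Why: Riley allylic oxidation (ene reaction, then [2,3]-sigmatropic shift): of the allylic positions of the exocyclic alkene only C15 can react because C13 is a bridgehead, the tetrasubstituted C8=C9 alkene is shielded at C9 by quaternary C10 and bridgehead C11, and oxygen should arrive on the exo face.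

Step 16
Reactants: 24
Product: 26 1α,6α-diacetoxy-12,15-diol (15-dihydro target; 12-OH and 15-OH syn), via boron chelate 25 (not isolated)
Conditions: Et2BOMe, THF/MeOH, −78 °C; NaBH4; MeOH co-evaporation
Reagents that add atoms: none
Why: Narasaka–Prasad syn-selective reduction of the β-hydroxy ketone: the O15-bound diethylboron unit chelates and shields the C12 carbonyl on the face of the two-carbon bridge, so external hydride should attack from the alkene-side face and place the 12-OH syn to O15 and to the C15–C16 bridge, as in the target.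

Step 17
Reactants: 26
Product: 27 1α,6α-diacetoxyjungermannenone C
Conditions: MnO2, CH2Cl2, 25 °C
Reagents that add atoms: none
Why: MnO2 oxidises only the allylic 15-alcohol to the α-methylene ketone; the non-allylic 12-OH and the acetates should be untouched.

## Compound list

1 | 1,4-dioxaspiro[4.5]deca-6,9-dien-8-one | O=C1C=CC2(OCCO2)C=C1 | starting material
2 | potassium trifluoro(prop-1-en-2-yl)borate | [K+].C=C(C)[B-](F)(F)F | starting material
3 | (S)-10-(prop-1-en-2-yl)-1,4-dioxaspiro[4.5]dec-6-en-8-one | O=C1C=CC2(OCCO2)[C@H](C(C)=C)C1 | intermediate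
4 | (9R,10S)-9-methyl-10-(prop-1-en-2-yl)-1,4-dioxaspiro[4.5]dec-6-en-8-one (major epimer shown) | O=C1C=CC2(OCCO2)[C@H](C(C)=C)[C@H]1C | intermediate
5 | acrolein | C=CC=O | starting material
6 | (9S,10R)-9-(1-hydroxyprop-2-en-1-yl)-9-methyl-10-(prop-1-en-2-yl)-1,4-dioxaspiro[4.5]dec-6-en-8-one (carbinol epimers) | O=C1C=CC2(OCCO2)[C@H](C(C)=C)[C@@]1(C)C(O)C=C | intermediate
7 | (9S,10R)-9-methyl-9-(prop-2-enoyl)-10-(prop-1-en-2-yl)-1,4-dioxaspiro[4.5]dec-6-en-8-one | O=C1C=CC2(OCCO2)[C@H](C(C)=C)[C@@]1(C)C(=O)C=C | intermediate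
8 | tertiary C4 radical from 7 | O=C1C=CC2(OCCO2)[C@H]([C](C)C)[C@@]1(C)C(=O)C=C | intermediate (not isolated)
9 | cyclised C2 α-keto radical | O=C1C=CC2(OCCO2)[C@@H]3C(C)(C)C[CH]C(=O)[C@@]13C | intermediate (not isolated)
10 | 6,6-ethylenedioxy-4,4,10-trimethyl-trans-decal-7-ene-1,9-dione (5R,10S) | O=C1C=CC2(OCCO2)[C@@H]3C(C)(C)CCC(=O)[C@@]13C | intermediate
11 | 6,6-ethylenedioxy-1α-hydroxy-4,4,10-trimethyl-trans-decal-7-en-9-one | O=C1C=CC2(OCCO2)[C@@H]3C(C)(C)CC[C@H](O)[C@@]13C | intermediate
12 | 6,6-ethylenedioxy-1α-triethylsilyloxy-4,4,10-trimethyl-trans-decal-7-en-9-one | O=C1C=CC2(OCCO2)[C@@H]3C(C)(C)CC[C@H](O[Si](CC)(CC)CC)[C@@]13C | intermediate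
13 | 6,6-ethylenedioxy-1α-triethylsilyloxy-4,4,10-trimethyl-trans-decalin-9-one | O=C1CCC2(OCCO2)[C@@H]3C(C)(C)CC[C@H](O[Si](CC)(CC)CC)[C@@]13C | intermediate
14 | 3-(trimethylsilyl)but-3-en-2-one | CC(=O)C(=C)[Si](C)(C)C | starting material
15 | 8-[3-oxo-2-(trimethylsilyl)butyl] derivative of 13 (diastereomers) | O=C1C(CC([Si](C)(C)C)C(C)=O)CC2(OCCO2)[C@@H]3C(C)(C)CC[C@H](O[Si](CC)(CC)CC)[C@@]13C | intermediate (not isolated)
16 | 8-(3-oxobutyl) derivative of 13 | O=C1C(CCC(C)=O)CC2(OCCO2)[C@@H]3C(C)(C)CC[C@H](O[Si](CC)(CC)CC)[C@@]13C | intermediate (not isolated)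
17 | tricyclic 9(11)-en-12-one; 6,6-ethylenedioxy; 1α-OSiEt3 (C8 epimers) | O=C1C=C2C(CC1)CC3(OCCO3)[C@@H]4C(C)(C)CC[C@H](O[Si](CC)(CC)CC)[C@@]24C | intermediate
18 | 1α-hydroxy tricyclic 9(11)-ene-6,12-dione | O=C1C=C2C(CC1)CC(=O)[C@@H]4C(C)(C)CC[C@H](O)[C@@]24C | intermediate
19 | 1α,6α-dihydroxy tricyclic 9(11)-en-12-one | O=C1C=C2C(CC1)C[C@H](O)[C@@H]4C(C)(C)CC[C@H](O)[C@@]24C | intermediate
20 | 1α,6α-diacetoxy tricyclic 9(11)-en-12-one | O=C1C=C2C(CC1)C[C@H](OC(C)=O)[C@@H]4C(C)(C)CC[C@H](OC(C)=O)[C@@]24C | intermediate
21 | 2,3-dibromoprop-1-ene | C=C(Br)CBr | starting material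
22 | 1α,6α-diacetoxy-11β-(2-bromoprop-2-en-1-yl) tricyclic 8(9)-en-12-one | C=C(Br)C[C@@H]1C2=C(CCC1=O)C[C@H](OC(C)=O)[C@@H]4C(C)(C)CC[C@H](OC(C)=O)[C@@]24C | intermediate
23 | tetracyclic 12-ketone; 1α,6α-diacetoxy; 16(17)-methylene; C15 = CH2 | C=C1C[C@@H]2C3=C(C[C@H](OC(C)=O)[C@@H]4C(C)(C)CC[C@H](OC(C)=O)[C@@]34C)C[C@H]1C2=O | intermediate
24 | 15-exo-hydroxy derivative of 23 | C=C1[C@@H](O)[C@@H]2C3=C(C[C@H](OC(C)=O)[C@@H]4C(C)(C)CC[C@H](OC(C)=O)[C@@]34C)C[C@H]1C2=O | intermediate
25 | O15-diethylboryl chelate of 24 | C=C1[C@@H](OB(CC)CC)[C@@H]2C3=C(C[C@H](OC(C)=O)[C@@H]4C(C)(C)CC[C@H](OC(C)=O)[C@@]34C)C[C@H]1C2=O | intermediate (not isolated)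
26 | 1α,6α-diacetoxy-12,15-diol (syn) | C=C1[C@@H](O)[C@@H]2C3=C(C[C@H](OC(C)=O)[C@@H]4C(C)(C)CC[C@H](OC(C)=O)[C@@]34C)C[C@H]1[C@@H]2O | intermediate
27 | 1α,6α-diacetoxyjungermannenone C | C=C1C(=O)[C@@H]2C3=C(C[C@H](OC(C)=O)[C@@H]4C(C)(C)CC[C@H](OC(C)=O)[C@@]34C)C[C@H]1[C@@H]2O | target

## Count and risks

Total step count: 17. Longest linear sequence: 17 steps (from 1).

Steps most likely to fail:

1. Step 14. Base-mediated isomerisation of the β,γ-enone into conjugation (C11 becomes sp2 and can no longer bridge) and reduction of the vinyl bromide may outrun the C–C coupling. The fallback sets out from 20 and returns at 23. Enone 20 is alkylated with propargyl bromide (KOt-Bu, t-BuOH/THF) to the 11β-propargyl ketone F1. Kinetic silylation at C13 (LiN(SiMe3)2, t-BuMe2SiCl, THF, −78 °C) gives the silyl enol ether F2. Ph3PAuNTf2 (monovalent gold, 5 mol %) in CH2Cl2/MeOH at 25 °C should then effect a 5-exo-dig Conia-ene-type carbocyclization of the enol ether onto the alkyne and give 23 after protodeauration.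

2. Step 16. Facial control at C12 may be lost if the boron chelate cannot span O15 and the C12 carbonyl, or if hydride is delivered intramolecularly from an O15-bound borohydride, which would give the anti diol. The fallback sets out from 24 and returns at 26. Silylation (t-BuMe2SiOTf, 2,6-lutidine, CH2Cl2) gives the 15-exo silyl ether F3, whose bulky group blocks the two-carbon-bridge face of the C12 carbonyl. NaBH4 (MeOH, 0 °C) must then attack from the alkene-side face and give the 12-alcohol F4, and HF·pyridine (THF) removes the silyl group to give 26.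

3. Step 13. Under the alkoxide base the acetates may be cleaved, or the C1 acetyl group may be transferred to the neighbouring C11 carbanion (peri position), and over-alkylation at C11 is possible. The fallback sets out from 19 and returns at 22. Diol 19 is silylated (Et3SiOTf, 2,6-lutidine) to the bis(triethylsilyl) ether F5. Deconjugative alkylation (KOt-Bu, 21) gives the 11β-(2-bromoallyl) ketone F6, HF·pyridine gives the diol F7, and acetylation (Ac2O, DMAP, pyridine) gives 22.

## Further compounds

F1 | step 14 | 1α,6α-diacetoxy-11β-(prop-2-yn-1-yl) tricyclic 8(9)-en-12-one | C#CC[C@@H]1C2=C(CCC1=O)C[C@H](OC(C)=O)[C@@H]4C(C)(C)CC[C@H](OC(C)=O)[C@@]24C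
F2 | step 14 | 12-(tert-butyldimethylsilyloxy)-12(13)-ene silyl enol ether of F1 | C#CC[C@@H]1C2=C(CC=C1O[Si](C)(C)C(C)(C)C)C[C@H](OC(C)=O)[C@@H]4C(C)(C)CC[C@H](OC(C)=O)[C@@]24C
F3 | step 16 | 15-exo-(tert-butyldimethylsilyloxy) derivative of 23 | C=C1[C@@H](O[Si](C)(C)C(C)(C)C)[C@@H]2C3=C(C[C@H](OC(C)=O)[C@@H]4C(C)(C)CC[C@H](OC(C)=O)[C@@]34C)C[C@H]1C2=O
F4 | step 16 | 15-O-(tert-butyldimethylsilyl) ether of 26 | C=C1[C@@H](O[Si](C)(C)C(C)(C)C)[C@@H]2C3=C(C[C@H](OC(C)=O)[C@@H]4C(C)(C)CC[C@H](OC(C)=O)[C@@]34C)C[C@H]1[C@@H]2O
F5 | step 13 | 1α,6α-bis(triethylsilyloxy) tricyclic 9(11)-en-12-one | O=C1C=C2C(CC1)C[C@H](O[Si](CC)(CC)CC)[C@@H]4C(C)(C)CC[C@H](O[Si](CC)(CC)CC)[C@@]24C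
F6 | step 13 | 1α,6α-bis(triethylsilyloxy)-11β-(2-bromoprop-2-en-1-yl) tricyclic 8(9)-en-12-one | C=C(Br)C[C@@H]1C2=C(CCC1=O)C[C@H](O[Si](CC)(CC)CC)[C@@H]4C(C)(C)CC[C@H](O[Si](CC)(CC)CC)[C@@]24C
F7 | step 13 | 1α,6α-dihydroxy-11β-(2-bromoprop-2-en-1-yl) tricyclic 8(9)-en-12-one | C=C(Br)C[C@@H]1C2=C(CCC1=O)C[C@H](O)[C@@H]4C(C)(C)CC[C@H](O)[C@@]24C
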